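Readings and results are calculated with constants of no real substance, and the scatter is random.

This flask gets less J than G, 0.250 M against 0.50 M, so J is the limiting reagent: it pays for half an exchange per G charged.

| setting | amber | flask |
|---|---|---|
| G | 0.50 M (fed, over 3.0 h) | 0.50 M (fed, over 3.0 h) |
| J | 0.25 M | 0.250 M |
| Z | 1 M | 1.00 M |
| remark | the very flask that is asked about, followed so far; the fed solution adds 0.10 times the starting volume | the fed solution adds 0.10 times the starting volume |
| time |  | 6.0 d |

amber run (percent of the G charged)

| time / h | G / % | L / % | X / % |
|---|---|---|---|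
| 1.33 | 40.2 | 4.5 | 1.3 |
| 2.50 | 70.9 | 11.7 | 1.6 |
| 4.00 | 75.1 | 22.6 | 2.3 |
| 6.00 | 66.4 | 33.7 | 3.9 |
| 10.0 | 60.0 | 36.9 | 3.5 |
| 15.0 | 56.7 | 39.2 | 2.9 |

(standard deviation of a reading: 1 percentage point)

1. part of the G gone at 6.0 d
2. the L standing at 6.0 d, as a percentage of the G charged
3. the X standing at 6.0 d, as a percentage of the G charged

- charges are per starting volume, the dose included; the dosed solution carries all of it
- the earlier runs were read with a standard deviation of 1 percentage point
- steps under discussion: Q + J <-> Z + D; X + J <-> Z + Q; L + J <-> Z + X; L -> E; G + J <-> Z + L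
- percentages count the whole charge, also what has not yet gone in

Follow one molecule of G, counting everything as fractions of the G charge. At each fork it takes a J and gives a Z, or goes back. At balance its odds of standing one rung up are L over G at the first fork and X over L at the second. Both odds contain the same J over Z, which no reading shows, so their quotient is free of it: two L trade into one G and one X. Taking the last amber reading, at 15.0 h, as balanced, we get 0.107 for this rung ratio, X times G over L squared. It is a reading, with 1 percentage point of scatter on an X of 2.9%.

First link: let all the J be spent, so that L plus twice X makes 50.0%, and let G, L and X fill the charge. The rung ratio then gives X 3.64%. But that amber reading has L plus twice X at 45.0%, short of 50.0%, so the spent J is the weak link: the gap may be J left, or unread Q. Reforged with 45.0%, and booking no E as a bare assumption that a reading at 15.0 h does not test for 6.0 d, the same reckoning gives X 2.86%, L 39.3% and G gone 42.1%. We commit to these for 6.0 d.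

The forecast gave 45.5%, 36% and 1.6%, an X below ours, holding that “E keeps G almost unchanged but lowers L”. The flask gives 43.9% of G gone, L 39.5% and X 2.82%.

    Q + J ⇌ Z + D (K = 13.0, k = 0.0742 /M/h)
    X + J ⇌ Z + Q (K = 43.8, k = 0.639 /M/h)
    L + J ⇌ Z + X (K = 11.0, k = 0.240 /M/h)
    L → E (k = 1.20 × 10⁻⁴ /h)
    G + J ⇌ Z + L (K = 110, k = 0.742 /M/h)

On these amounts the rung ratio comes to 0.101. Carried to the neighbour charged with 0.62 M of J, our 0.107 turns its G 22.5% and L 51.8% into X 12.8%, and that flask holds 11.9%. Our flask is nearly at rest: over the second half of the time X went from 2.93% to 2.82%, while E rose from 0.321% to 0.663%. Left to 60.0 d, it still drifts: E reaches 6.49%, X falls to 2.31%, the G gone stands at 44.9%, and L falls to 35.4%.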